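Assumption: the target SMILES has no stereocentre and no acyclic stereogenic double bond (the chromene C=C is cis by ring constraint), so the compound is achiral and no enantioselective step is needed.

## Retrosynthetic overview

1. Kazinol K ⇐ its bis-MOM ether ⇐ benzylic deoxygenation (ortho-carbonate/NaBH4) and conjugate reduction of a 2'-hydroxychalcone.
2. Chalcone ⇐ Claisen–Schmidt aldol condensation of a ring A methyl ketone (fragment 1) with a ring B chromene aldehyde (fragment 2); this makes the central C–C bond of the propane bridge.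
3. Fragment 1 ⇐ 2,4-dihydroxyacetophenone by O-prenylation and aromatic Claisen rearrangement (1,1-dimethylallyl group at C5).
4. Fragment 2 ⇐ 2-bromo-4,5-dimethoxybenzaldehyde by propargyl ether Claisen/electrocyclisation (pyran ring) and Stille prenylation at the bromide.
5. Ring order: both benzene rings are bought; the only ring formed is the 2H-pyran on ring B, closed before the fragments are joined.

## Route

### Fragment 1 (ring A ketone)

Step 1
Reactants: 1 1-(2,4-dihydroxyphenyl)ethan-1-one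
Product: 2 1-{2-hydroxy-4-[(3-methylbut-2-en-1-yl)oxy]phenyl}ethan-1-one
Conditions: prenyl bromide (1.05 equiv), K2CO3 (1.2 equiv), acetone, reflux
Reagents that add atoms: prenyl bromide (1-bromo-3-methylbut-2-ene), CC(C)=CCBr
Why: Williamson etherification is selective for the 4-OH because the 2-OH is locked in a hydrogen bond to the acetyl carbonyl.

Step 2
Reactants: 2 1-{2-hydroxy-4-[(3-methylbut-2-en-1-yl)oxy]phenyl}ethan-1-one
Product: 3 1-{2-(methoxymethoxy)-4-[(3-methylbut-2-en-1-yl)oxy]phenyl}ethan-1-one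
Conditions: NaH, THF/DMF, 0 °C; then MOMCl, 0 °C → rt
Reagents that add atoms: chloromethyl methyl ether (MOMCl), COCCl
Why: Irreversible deprotonation breaks the chelate and O-alkylation (MOM acetal formation) removes the hydrogen bond that would otherwise steer the next rearrangement to C3.

Step 3
Reactants: 3 1-{2-(methoxymethoxy)-4-[(3-methylbut-2-en-1-yl)oxy]phenyl}ethan-1-one
Product: 5 1-[4-hydroxy-2-(methoxymethoxy)-5-(2-methylbut-3-en-2-yl)phenyl]ethan-1-one, via ortho-dienone 4 (not isolated)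
Conditions: EtOH/H2O (4:1), degassed, sealed tube, 135 °C
Reagents that add atoms: none
Why: The aromatic Claisen rearrangement ([3,3]-sigmatropic shift) delivers the inverted 1,1-dimethylallyl group to the open C5 instead of C3, which is flanked by two oxygens, and the dienone tautomerises to the phenol; the water-accelerated conditions keep the temperature below that of the abnormal Claisen pathway.

Step 4
Reactants: 5 1-[4-hydroxy-2-(methoxymethoxy)-5-(2-methylbut-3-en-2-yl)phenyl]ethan-1-one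
Product: 6 1-[2,4-dihydroxy-5-(2-methylbut-3-en-2-yl)phenyl]ethan-1-one
Conditions: HCl (1 M in MeOH), rt
Reagents that add atoms: none
Why: Acid-catalysed acetal methanolysis removes the MOM group ortho to the carbonyl (especially labile) under conditions too mild to protonate the monosubstituted alkene.

Step 5
Reactants: 6 1-[2,4-dihydroxy-5-(2-methylbut-3-en-2-yl)phenyl]ethan-1-one
Product: 7 1-[2-hydroxy-4-(methoxymethoxy)-5-(2-methylbut-3-en-2-yl)phenyl]ethan-1-one
Conditions: MOMCl (1.1 equiv), i-Pr2NEt, CH2Cl2, 0 °C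
Reagents that add atoms: chloromethyl methyl ether (MOMCl), COCCl
Why: Selective O-alkylation of the free 4-OH, because the chelated 2-OH does not react with MOMCl and an amine base at 0 °C.

### Fragment 2 (ring B aldehyde)

Step 6
Reactants: 8 2-bromo-4,5-dimethoxybenzaldehyde
Product: 9 2-bromo-4,5-dihydroxybenzaldehyde
Conditions: BBr3 (3 equiv), CH2Cl2, −78 °C → rt; then H2O
Reagents that add atoms: none
Why: Lewis-acid cleavage of both aryl methyl ethers with BBr3 is done here, before any acid-sensitive alkene exists.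

Step 7
Reactants: 9 2-bromo-4,5-dihydroxybenzaldehyde
Product: 10 2-bromo-5-hydroxy-4-[(2-methylbut-3-yn-2-yl)oxy]benzaldehyde
Conditions: 3-chloro-3-methylbut-1-yne (1.2 equiv), K2CO3 (1.05 equiv), KI, CuI (10 mol%), DMF, 60 °C, Ar
Reagents that add atoms: 3-chloro-3-methylbut-1-yne, CC(C)(Cl)C#C
Why: Copper-catalysed O-propargylation takes place at the 4-OH, which is para to the formyl group, the more acidic phenol and the only one ionised by one equivalent of weak base.

Step 8
Reactants: 10 2-bromo-5-hydroxy-4-[(2-methylbut-3-yn-2-yl)oxy]benzaldehyde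
Product: 11 2-bromo-5-(methoxymethoxy)-4-[(2-methylbut-3-yn-2-yl)oxy]benzaldehyde
Conditions: MOMCl, i-Pr2NEt, CH2Cl2, 0 °C → rt
Reagents that add atoms: chloromethyl methyl ether (MOMCl), COCCl
Why: MOM protection of the remaining phenol gives a base-stable group that survives the thermal step, the coupling and the aldol.

Step 9
Reactants: 11 2-bromo-5-(methoxymethoxy)-4-[(2-methylbut-3-yn-2-yl)oxy]benzaldehyde
Product: 14 5-bromo-8-(methoxymethoxy)-2,2-dimethyl-2H-chromene-6-carbaldehyde, via allenylphenol 12 (not isolated), via ortho-quinone methide 13 (not isolated)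
Conditions: N,N-diethylaniline, 190 °C
Reagents that add atoms: none
Why: Propargyl aryl ether Claisen rearrangement to the only free ortho carbon, then a 1,5-hydrogen shift and oxa-6π electrocyclisation, closes the 2,2-dimethyl-2H-pyran ring.

Step 10
Reactants: 14 5-bromo-8-(methoxymethoxy)-2,2-dimethyl-2H-chromene-6-carbaldehyde
Product: 15 8-(methoxymethoxy)-2,2-dimethyl-5-(3-methylbut-2-en-1-yl)-2H-chromene-6-carbaldehyde
Conditions: tributyl(3-methylbut-2-en-1-yl)stannane (1.5 equiv), Pd(PPh3)4 (5 mol%), DMF, 100 °C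
Reagents that add atoms: tributyl(3-methylbut-2-en-1-yl)stannane, CCCC[Sn](CCCC)(CCCC)CC=C(C)C
Why: Stille cross-coupling works at the C–Br bond activated by the ortho formyl group, and reductive elimination at the less hindered allyl terminus gives the linear prenyl group without protecting the aldehyde.

### Fragment union and completion

Step 11
Reactants: 7 1-[2-hydroxy-4-(methoxymethoxy)-5-(2-methylbut-3-en-2-yl)phenyl]ethan-1-one; 15 8-(methoxymethoxy)-2,2-dimethyl-5-(3-methylbut-2-en-1-yl)-2H-chromene-6-carbaldehyde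
Product: 17 (2E)-1-[2-hydroxy-4-(methoxymethoxy)-5-(2-methylbut-3-en-2-yl)phenyl]-3-[8-(methoxymethoxy)-2,2-dimethyl-5-(3-methylbut-2-en-1-yl)-2H-chromen-6-yl]prop-2-en-1-one, via aldol adduct 16 (not isolated)
Conditions: KOH (50% aq), EtOH, rt, 48 h; then AcOH to pH 6 at 0 °C
Reagents that add atoms: none
Why: Claisen–Schmidt aldol condensation of the methyl ketone enolate with the non-enolisable aldehyde, followed by E1cB dehydration, gives the thermodynamically favoured E-enone; MOM ethers and all three alkenes are inert to base.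

Step 12
Reactants: 17 the chalcone from step 11
Product: 18 ethyl 5-(methoxymethoxy)-2-{(2E)-3-[8-(methoxymethoxy)-2,2-dimethyl-5-(3-methylbut-2-en-1-yl)-2H-chromen-6-yl]prop-2-enoyl}-4-(2-methylbut-3-en-2-yl)phenyl carbonate
Conditions: ClCO2Et (1.2 equiv), Et3N, CH2Cl2, 0 °C
Reagents that add atoms: ethyl chloroformate, CCOC(=O)Cl
Why: O-acylation of the only free phenol masks the acidic OH for the hydride step and installs the group that later drives the deoxygenation.

Step 13
Reactants: 18 the chalcone ethyl carbonate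
Product: 19 ethyl 5-(methoxymethoxy)-2-{3-[8-(methoxymethoxy)-2,2-dimethyl-5-(3-methylbut-2-en-1-yl)-2H-chromen-6-yl]propanoyl}-4-(2-methylbut-3-en-2-yl)phenyl carbonate
Conditions: [(Ph3P)CuH]6 (0.4 equiv), H2O (5 equiv), degassed toluene/THF, rt
Reagents that add atoms: none
Why: Conjugate (1,4) hydride reduction by the phosphine copper hydride touches only the enone C=C, leaving the vinyl, prenyl and chromene alkenes and the carbonate alone, and water protonates the copper enolate before it can attack the carbonate.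

Step 14
Reactants: 19 the dihydrochalcone ethyl carbonate
Product: 22 5-(methoxymethoxy)-2-{3-[8-(methoxymethoxy)-2,2-dimethyl-5-(3-methylbut-2-en-1-yl)-2H-chromen-6-yl]propyl}-4-(2-methylbut-3-en-2-yl)phenol, via benzylic carbinol 20 (not isolated), via ortho-quinone methide 21 (not isolated)
Conditions: NaBH4 (5 equiv), THF/H2O (1:1), 0 °C → rt
Reagents that add atoms: none
Why: Ortho-carbonate-assisted deoxygenation: hydride reduces the ketone, the carbonate migrates to the benzylic alkoxide and is expelled to give an ortho-quinone methide, and a second hydride adds 1,4 to give the methylene group under basic, alkene-safe conditions.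

Step 15
Reactants: 22 the bis-MOM 1,3-diarylpropane
Product: 23 Kazinol K, 4-{3-[8-hydroxy-2,2-dimethyl-5-(3-methylbut-2-en-1-yl)-2H-chromen-6-yl]propyl}-6-(2-methylbut-3-en-2-yl)benzene-1,3-diol
Conditions: HCl (1.25 M in MeOH), rt → 40 °C
Reagents that add atoms: none
Why: Acid-catalysed MOM acetal methanolysis frees both phenols; the prenyl group has no ortho hydroxyl to cyclise onto, and the dilute acid is too weak to protonate the terminal vinyl group or open the chromene.

## Compound list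

1 | 1-(2,4-dihydroxyphenyl)ethan-1-one | CC(=O)c1ccc(O)cc1O | starting material
2 | 1-{2-hydroxy-4-[(3-methylbut-2-en-1-yl)oxy]phenyl}ethan-1-one | CC(=O)c1ccc(OCC=C(C)C)cc1O | intermediate
3 | 1-{2-(methoxymethoxy)-4-[(3-methylbut-2-en-1-yl)oxy]phenyl}ethan-1-one | CC(=O)c1ccc(OCC=C(C)C)cc1OCOC | intermediate
4 | 4-acetyl-3-(methoxymethoxy)-6-(2-methylbut-3-en-2-yl)cyclohexa-2,4-dien-1-one (ortho-dienone, racemic, not isolated) | CC(=O)C1=CC(C(C)(C)C=C)C(=O)C=C1OCOC | intermediate
5 | 1-[4-hydroxy-2-(methoxymethoxy)-5-(2-methylbut-3-en-2-yl)phenyl]ethan-1-one | CC(=O)c1cc(C(C)(C)C=C)c(O)cc1OCOC | intermediate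
6 | 1-[2,4-dihydroxy-5-(2-methylbut-3-en-2-yl)phenyl]ethan-1-one | CC(=O)c1cc(C(C)(C)C=C)c(O)cc1O | intermediate
7 | 1-[2-hydroxy-4-(methoxymethoxy)-5-(2-methylbut-3-en-2-yl)phenyl]ethan-1-one (fragment 1) | CC(=O)c1cc(C(C)(C)C=C)c(OCOC)cc1O | intermediate
8 | 2-bromo-4,5-dimethoxybenzaldehyde | O=Cc1cc(OC)c(OC)cc1Br | starting material
9 | 2-bromo-4,5-dihydroxybenzaldehyde | O=Cc1cc(O)c(O)cc1Br | intermediate
10 | 2-bromo-5-hydroxy-4-[(2-methylbut-3-yn-2-yl)oxy]benzaldehyde | O=Cc1cc(O)c(OC(C)(C)C#C)cc1Br | intermediate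
11 | 2-bromo-5-(methoxymethoxy)-4-[(2-methylbut-3-yn-2-yl)oxy]benzaldehyde | O=Cc1cc(OCOC)c(OC(C)(C)C#C)cc1Br | intermediate
12 | 2-bromo-4-hydroxy-5-(methoxymethoxy)-3-(3-methylbuta-1,2-dien-1-yl)benzaldehyde (allenylphenol, not isolated) | O=Cc1cc(OCOC)c(O)c(C=C=C(C)C)c1Br | intermediate
13 | (3E)-2-bromo-5-(methoxymethoxy)-3-(3-methylbut-2-en-1-ylidene)-4-oxocyclohexa-1,5-diene-1-carbaldehyde (ortho-quinone methide, vinyl group on the side of the ring carbonyl, not isolated) | O=CC1=C(Br)/C(=C/C=C(C)C)C(=O)C(OCOC)=C1 | intermediate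
14 | 5-bromo-8-(methoxymethoxy)-2,2-dimethyl-2H-chromene-6-carbaldehyde | O=Cc1cc(OCOC)c2OC(C)(C)C=Cc2c1Br | intermediate
15 | 8-(methoxymethoxy)-2,2-dimethyl-5-(3-methylbut-2-en-1-yl)-2H-chromene-6-carbaldehyde (fragment 2) | O=Cc1cc(OCOC)c2OC(C)(C)C=Cc2c1CC=C(C)C | intermediate
16 | 3-hydroxy-1-[2-hydroxy-4-(methoxymethoxy)-5-(2-methylbut-3-en-2-yl)phenyl]-3-[8-(methoxymethoxy)-2,2-dimethyl-5-(3-methylbut-2-en-1-yl)-2H-chromen-6-yl]propan-1-one (aldol adduct, racemic, not isolated) | C=CC(C)(C)c1cc(C(=O)CC(O)c2cc(OCOC)c3OC(C)(C)C=Cc3c2CC=C(C)C)c(O)cc1OCOC | intermediate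
17 | (2E)-1-[2-hydroxy-4-(methoxymethoxy)-5-(2-methylbut-3-en-2-yl)phenyl]-3-[8-(methoxymethoxy)-2,2-dimethyl-5-(3-methylbut-2-en-1-yl)-2H-chromen-6-yl]prop-2-en-1-one | C=CC(C)(C)c1cc(C(=O)/C=C/c2cc(OCOC)c3OC(C)(C)C=Cc3c2CC=C(C)C)c(O)cc1OCOC | intermediate
18 | ethyl 5-(methoxymethoxy)-2-{(2E)-3-[8-(methoxymethoxy)-2,2-dimethyl-5-(3-methylbut-2-en-1-yl)-2H-chromen-6-yl]prop-2-enoyl}-4-(2-methylbut-3-en-2-yl)phenyl carbonate | C=CC(C)(C)c1cc(C(=O)/C=C/c2cc(OCOC)c3OC(C)(C)C=Cc3c2CC=C(C)C)c(OC(=O)OCC)cc1OCOC | intermediate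
19 | ethyl 5-(methoxymethoxy)-2-{3-[8-(methoxymethoxy)-2,2-dimethyl-5-(3-methylbut-2-en-1-yl)-2H-chromen-6-yl]propanoyl}-4-(2-methylbut-3-en-2-yl)phenyl carbonate | C=CC(C)(C)c1cc(C(=O)CCc2cc(OCOC)c3OC(C)(C)C=Cc3c2CC=C(C)C)c(OC(=O)OCC)cc1OCOC | intermediate
20 | ethyl 2-{1-hydroxy-3-[8-(methoxymethoxy)-2,2-dimethyl-5-(3-methylbut-2-en-1-yl)-2H-chromen-6-yl]propyl}-5-(methoxymethoxy)-4-(2-methylbut-3-en-2-yl)phenyl carbonate (benzylic carbinol, racemic, not isolated) | C=CC(C)(C)c1cc(C(O)CCc2cc(OCOC)c3OC(C)(C)C=Cc3c2CC=C(C)C)c(OC(=O)OCC)cc1OCOC | intermediate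
21 | (6Z)-3-(methoxymethoxy)-6-{3-[8-(methoxymethoxy)-2,2-dimethyl-5-(3-methylbut-2-en-1-yl)-2H-chromen-6-yl]propylidene}-4-(2-methylbut-3-en-2-yl)cyclohexa-2,4-dien-1-one (ortho-quinone methide, drawn as one geometric isomer, either gives the same product, not isolated) | C=CC(C)(C)C1=C/C(=C/CCc2cc(OCOC)c3OC(C)(C)C=Cc3c2CC=C(C)C)C(=O)C=C1OCOC | intermediate
22 | 5-(methoxymethoxy)-2-{3-[8-(methoxymethoxy)-2,2-dimethyl-5-(3-methylbut-2-en-1-yl)-2H-chromen-6-yl]propyl}-4-(2-methylbut-3-en-2-yl)phenol | C=CC(C)(C)c1cc(CCCc2cc(OCOC)c3OC(C)(C)C=Cc3c2CC=C(C)C)c(O)cc1OCOC | intermediate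
23 | Kazinol K, 4-{3-[8-hydroxy-2,2-dimethyl-5-(3-methylbut-2-en-1-yl)-2H-chromen-6-yl]propyl}-6-(2-methylbut-3-en-2-yl)benzene-1,3-diol (achiral) | C=CC(C)(C)c1cc(CCCc2cc(O)c3c(c2CC=C(C)C)C=CC(C)(C)O3)c(O)cc1O | target

## Count and risks

Total steps: 15. Longest linear sequence: 10 steps (steps 1–5 or 6–10, then 11–15).

The three steps most likely to fail:

Step 3, the Claisen rearrangement. It may give some C3 product, lose the prenyl group or drift into abnormal Claisen products. The fallback sets out from 1 and comes back at 6, and replaces the sigmatropic shift by a cross-coupling. Bromination of 1 (Br2, AcOH, rt) gives 1-(5-bromo-2,4-dihydroxyphenyl)ethan-1-one F1. Capping both phenols (NaH, MOMCl, DMF) gives 1-[5-bromo-2,4-bis(methoxymethoxy)phenyl]ethan-1-one F2. A γ-selective Suzuki–Miyaura coupling with potassium trifluoro(3-methylbut-2-en-1-yl)borate (Pd(OAc)2, 1,1'-bis(di-tert-butylphosphino)ferrocene Fe(C5H4P(t-Bu)2)2, K2CO3, THF/H2O, reflux) bonds the tertiary allyl carbon to the ring and gives 1-[2,4-bis(methoxymethoxy)-5-(2-methylbut-3-en-2-yl)phenyl]ethan-1-one F3. Methanolic HCl then removes both MOM groups to give 6.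

Step 10, the Stille prenylation. The bromide has two ortho neighbours, and some branched (1,1-dimethylallyl) isomer may form. The fallback sets out from 14 and comes back at 15, and separates C–C bond formation from installation of the trisubstituted alkene. Stille coupling with allyltributylstannane (Pd(PPh3)4, DMF, 90 °C), which has no regiochemical ambiguity, gives 8-(methoxymethoxy)-2,2-dimethyl-5-(prop-2-en-1-yl)-2H-chromene-6-carbaldehyde F4. Cross-metathesis of its terminal alkene with excess 2-methylbut-2-ene (second-generation Grubbs catalyst RuCl2(=CHPh)(PCy3)(H2IMes), CH2Cl2, 40 °C) then gives 15; the ring-bound chromene alkene is not expected to take part.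

Step 13, the conjugate reduction. Over-reduction, or transfer of the carbonate to the copper enolate, could lower the yield. The fallback sets out from 17 and comes back at 19, and reverses the order of reduction and acylation with a non-hydridic reductant. The free-phenol chalcone 17 is reduced with Na2S2O4 and NaHCO3 in dioxane/H2O at 80 °C (sulfinate addition and loss of SO2, inert to isolated alkenes) to 1-[2-hydroxy-4-(methoxymethoxy)-5-(2-methylbut-3-en-2-yl)phenyl]-3-[8-(methoxymethoxy)-2,2-dimethyl-5-(3-methylbut-2-en-1-yl)-2H-chromen-6-yl]propan-1-one F5. Acylation of F5 with ClCO2Et and Et3N in CH2Cl2 at 0 °C gives 19.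

## Further compounds

F1 | step 3 | 1-(5-bromo-2,4-dihydroxyphenyl)ethan-1-one | CC(=O)c1cc(Br)c(O)cc1O
F2 | step 3 | 1-[5-bromo-2,4-bis(methoxymethoxy)phenyl]ethan-1-one | CC(=O)c1cc(Br)c(OCOC)cc1OCOC
F3 | step 3 | 1-[2,4-bis(methoxymethoxy)-5-(2-methylbut-3-en-2-yl)phenyl]ethan-1-one | CC(=O)c1cc(C(C)(C)C=C)c(OCOC)cc1OCOC
F4 | step 10 | 8-(methoxymethoxy)-2,2-dimethyl-5-(prop-2-en-1-yl)-2H-chromene-6-carbaldehyde | O=Cc1cc(OCOC)c2OC(C)(C)C=Cc2c1CC=C
F5 | step 13 | 1-[2-hydroxy-4-(methoxymethoxy)-5-(2-methylbut-3-en-2-yl)phenyl]-3-[8-(methoxymethoxy)-2,2-dimethyl-5-(3-methylbut-2-en-1-yl)-2H-chromen-6-yl]propan-1-one | C=CC(C)(C)c1cc(C(=O)CCc2cc(OCOC)c3OC(C)(C)C=Cc3c2CC=C(C)C)c(O)cc1OCOC
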